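**Strategy.** Ring C is cut at O1–C2 and C4–C4a. Because the 2'-OH of ring B sits ortho to C2, the atoms O2'–C2'–C1'–C2–C3–C4 are a latent coumarin lactone, and with the fused dimethylpyran this is xanthyletin. The key step lithiates a MOM-protected ring-A phenol at C4a (between two oxygens), opens the lactone at C4, and unmasks O1 and the 2'-OH. The resulting flavylium/hemiketal/chalcone mixture then drains through a cinchona-thiourea-controlled 6-endo oxa-Michael closure into the 2S flavanone. The precursors are an open prenylated arene and a tricyclic coumarin. A peri-selective 5-O-demethylation ends the route.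

Key step: step 3

Remark: flavanone numbering is used throughout (O1, C2, C3, C4, C4a, C5–C8, C8a; ring B primed).
Assumption: xanthyletin is bought as the isolated natural coumarin offered by natural-product suppliers.
Assumption: Si-face delivery of O1 (2S) is assigned to the quinidine-derived thiourea by model only. The quinine-derived pseudoenantiomer is the mirror-image option.

Step 1
Reactants: 1 3,5-dimethoxyphenol
Product: 2 1,3-dimethoxy-5-(methoxymethoxy)benzene
Conditions: NaH, MOMCl, DMF, 0 °C to rt
Reagents that add atoms: chloromethyl methyl ether (MOMCl), COCCl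
Why: Williamson-type O-alkylation of the sodium phenoxide should be clean, and the MOM acetal serves both as the mask of the future O1 and as the chelating director for the two lithiations that follow.

Step 2
Reactants: 2 1,3-dimethoxy-5-(methoxymethoxy)benzene; 3 prenyl bromide
Product: 5 1,5-dimethoxy-3-(methoxymethoxy)-2-(3-methylbut-2-en-1-yl)benzene, via 2-lithio arene 4 (not isolated)
Conditions: n-BuLi, THF, 0 °C; CuBr·SMe2 (10 mol%), 3, −78 °C to rt
Reagents that add atoms: none
Why: Directed ortho-metalation followed by copper-assisted SN2 allylation: the MOM acetal steers n-BuLi to one of the two symmetry-equivalent carbons flanked by OMOM and OMe rather than to the carbon between the two OMe groups, and prenyl bromide should couple at its primary carbon.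

Step 3
Reactants: 5 1,5-dimethoxy-3-(methoxymethoxy)-2-(3-methylbut-2-en-1-yl)benzene; 6 xanthyletin
Product: 13 (2S)-2-(7-hydroxy-2,2-dimethyl-2H-chromen-6-yl)-5,7-dimethoxy-8-prenylchroman-4-one, via aryllithium 7 (not isolated), via lithium Z-chalcone phenoxide 8 (not isolated), via flavylium chloride 9 (not isolated), via hemiketal 10 (not isolated), via Z-chalcone 11 (not isolated), via E-chalcone 12 (not isolated)
Conditions: n-BuLi, THF, 0 °C; 6, THF, −78 to −40 °C; HCl (2 M in MeOH), 0 °C to rt; NaHCO3, H2O, to pH 6–7, 0 °C; solvent swap to toluene, salts filtered off; quinidine-derived thiourea (9-amino-9-deoxy-epi-quinidine N'-3,5-bis(trifluoromethyl)phenyl thiourea, 10 mol%), −20 °C, Ar, dark; no intermediate isolated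
Reagents that add atoms: water, O
Why: Proposed new method: MOM-directed ortho-lithiation of 5 at the ring-A carbon between OMOM and OMe gives 7, whose 1,2-addition to the lactone carbonyl of 6 makes C4–C4a and expels the ring-B 2'-phenoxide (8); methanolic HCl then frees O1 and parks everything as flavylium salt 9 (whose positive charge also shields the pyran alkene from acid), and NaHCO3/water releases it as the interconverting set 10, 11 and 12. The closest known reaction types are the addition of aryl organometallics to coumarins (the classical entry to 2-arylbenzopyrylium salts), the relaxation of 2,2'-dihydroxychalcone–flavylium networks to flavanones and the cinchona-thiourea-catalysed cyclisation of 2'-hydroxychalcones, so that only their merger without isolation is new. Ring C, the only ring closed, forms by 6-endo-trig oxa-Michael addition of O1 to C2 of 12, followed by ketonisation at C3. C2 is set by the catalyst: the thiourea holds the C4 carbonyl, the quinuclidine takes the O1 proton, and O1 is delivered to the Si face of C2, which gives 2S. The step is stereoconvergent because the racemic hemiketal 10 and the Z-chalcone 11 feed 12 by ring-chain tautomerism and by rotation about the C2–C3 bond, whose double-bond character is lowered by the 2'-OH/4'-O donors of ring B, while the twisted 6'-methoxy aryl ketone makes closure strongly downhill and slows the reverse reaction that would racemise 13. Needed are lithiation at C4a and not at C6 or the prenyl CH2 (MOM chelation, the prenyl group turning the acetal toward C4a), 1,2- over 1,4-addition and single addition (hard, doubly ortho-substituted aryllithium at −78 °C), and closure to the 8-prenyl and not the 6-prenyl isomer (the C5 oxygen is capped as its methyl ether, so O1 is the only ring-A phenol).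

Step 4
Reactants: 13 (2S)-2-(7-hydroxy-2,2-dimethyl-2H-chromen-6-yl)-5,7-dimethoxy-8-prenylchroman-4-one
Product: 14 maackiaflavanone A
Conditions: BCl3 (2.2 equiv), CH2Cl2, −78 to −40 °C; ice-water quench
Reagents that add atoms: none
Why: Chelation-controlled aryl methyl ether cleavage: BCl3 bridges the C4 carbonyl and the peri 5-OMe so that chloride removes only that methyl group, the 7-OMe has no such anchor, the prenyl group has no free ortho phenol to cyclise onto, and at low temperature the C2–O1 bond should stay intact so that 2S is retained.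

**Compound list**
1 | 3,5-dimethoxyphenol | COc1cc(O)cc(OC)c1 | starting material
2 | 1,3-dimethoxy-5-(methoxymethoxy)benzene | COCOc1cc(OC)cc(OC)c1 | intermediate
3 | prenyl bromide (1-bromo-3-methylbut-2-ene) | CC(C)=CCBr | starting material
4 | 2-lithio-1,5-dimethoxy-3-(methoxymethoxy)benzene | [Li]c1c(OC)cc(OC)cc1OCOC | intermediate
5 | 1,5-dimethoxy-3-(methoxymethoxy)-2-(3-methylbut-2-en-1-yl)benzene | COCOc1cc(OC)cc(OC)c1CC=C(C)C | intermediate
6 | xanthyletin (8,8-dimethyl-2H,8H-pyrano[3,2-g]chromen-2-one) | CC1(C)C=Cc2cc3ccc(=O)oc3cc2O1 | starting material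
7 | 2-lithio-1,5-dimethoxy-3-(methoxymethoxy)-4-(3-methylbut-2-en-1-yl)benzene | [Li]c1c(OC)cc(OC)c(CC=C(C)C)c1OCOC | intermediate
8 | lithium 6-[(Z)-3-(4,6-dimethoxy-2-(methoxymethoxy)-3-prenylphenyl)-3-oxoprop-1-enyl]-2,2-dimethyl-2H-chromen-7-olate | [Li+].[O-]c1cc2OC(C)(C)C=Cc2cc1/C=C\C(=O)c1c(OC)cc(OC)c(CC=C(C)C)c1OCOC | intermediate
9 | 2-(2-hydroxy-4,6-dimethoxy-3-prenylphenyl)-8,8-dimethyl-8H-pyrano[3,2-g]chromen-1-ium chloride | COc1cc(OC)c(CC=C(C)C)c(O)c1-c1ccc2cc3C=CC(C)(C)Oc3cc2[o+]1.[Cl-] | intermediate
10 | 2-(2-hydroxy-4,6-dimethoxy-3-prenylphenyl)-8,8-dimethyl-2H,8H-pyrano[3,2-g]chromen-2-ol (racemic hemiketal) | COc1cc(OC)c(CC=C(C)C)c(O)c1C1(O)C=Cc2cc3C=CC(C)(C)Oc3cc2O1 | intermediate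
11 | (Z)-1-(2-hydroxy-4,6-dimethoxy-3-prenylphenyl)-3-(7-hydroxy-2,2-dimethyl-2H-chromen-6-yl)prop-2-en-1-one | COc1cc(OC)c(CC=C(C)C)c(O)c1C(=O)/C=C\c1cc2C=CC(C)(C)Oc2cc1O | intermediate
12 | (E)-1-(2-hydroxy-4,6-dimethoxy-3-prenylphenyl)-3-(7-hydroxy-2,2-dimethyl-2H-chromen-6-yl)prop-2-en-1-one | COc1cc(OC)c(CC=C(C)C)c(O)c1C(=O)/C=C/c1cc2C=CC(C)(C)Oc2cc1O | intermediate
13 | (2S)-2-(7-hydroxy-2,2-dimethyl-2H-chromen-6-yl)-5,7-dimethoxy-8-(3-methylbut-2-en-1-yl)chroman-4-one | COc1cc(OC)c2c(c1CC=C(C)C)O[C@H](c1cc3c(cc1O)OC(C)(C)C=C3)CC2=O | intermediate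
14 | maackiaflavanone A, (2S)-5-hydroxy-2-(7-hydroxy-2,2-dimethyl-2H-chromen-6-yl)-7-methoxy-8-(3-methylbut-2-en-1-yl)chroman-4-one | COc1cc(O)c2c(c1CC=C(C)C)O[C@H](c1cc3c(cc1O)OC(C)(C)C=C3)CC2=O | target

Total steps: 4. Longest linear sequence: 4 steps (1 → 2 → 5 → 13 → 14).

**Steps most likely to fail**

1. **Step 3 (key step).**
   - What may go wrong: insufficient facial selectivity in the ring closure; an uncatalysed background closure during neutralisation; or erosion of enantiopurity by reversible opening of ring C through the ring-B quinone-methide pathway.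
   - Fallback (known chemistry only): it sets out from 5 and 6 and runs the same lithiation, lactone opening and HCl stage through 7–12. Ring C is then closed without chiral control (NaOAc, EtOH, 50 °C) to the racemic 5,7-dimethoxy-8-prenylflavanone F1.
   - F1 is resolved kinetically by asymmetric transfer hydrogenation: Cp*RhCl(TsDPEN), the ligand antipode that consumes the 2R ketone, HCO2H/Et3N, EtOAc, rt, stopped near half conversion. The 2R ketone should be reduced to the cis-(2R,4R)-flavan-4-ol F2. The unreacted 2S ketone is 13, where the route is rejoined.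

2. **Step 4.**
   - What may go wrong: Lewis-acid-assisted ionisation of the C2–O1 bond, helped by the electron-rich ring B, which leads to racemisation; and addition of the HCl released from the free 2'-OH to the prenyl or pyran alkene.
   - Fallback: it sets out from 13 and masks the labilising phenol first (TBSCl, imidazole, CH2Cl2, 0 °C) as the 2'-O-TBS ether F3. This weakens the ring-B donor, blocks the quinone-methide path and leaves no proton source for BCl3.
   - Chelation-controlled demethylation (BCl3, CH2Cl2, −78 °C) should then give the 5-hydroxy 2'-O-TBS flavanone F4. Buffered desilylation (HF·pyridine, pyridine/THF, 0 °C) comes back to the route at 14.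

3. **Step 2.**
   - What may go wrong: competing lithiation between the two methoxy groups, and SN2' coupling that places a reverse-prenyl group.
   - Fallback: it sets out from 1 and moves the C–C bond formation to a sigmatropic step. O-alkylation with 3-chloro-3-methylbut-1-yne (CuCl2 cat., DBU, MeCN, 0 °C) gives the 1,1-dimethylpropargyl ether F5. Semi-hydrogenation (H2, Pd/CaCO3 poisoned with Pb(OAc)2, quinoline, EtOAc) gives the 1,1-dimethylallyl ether F6.
   - Aromatic Claisen rearrangement (toluene, 110 °C) gives 3,5-dimethoxy-2-prenylphenol F7. The two ortho positions are equivalent by symmetry, so only one prenyl phenol can form. MOM protection (NaH, MOMCl, DMF) comes back to the route at 5.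

**Further compounds**
F1 | step 3 | racemic 2-(7-hydroxy-2,2-dimethyl-2H-chromen-6-yl)-5,7-dimethoxy-8-prenylchroman-4-one | COc1cc(OC)c2c(c1CC=C(C)C)OC(c1cc3c(cc1O)OC(C)(C)C=C3)CC2=O
F2 | step 3 | cis-(2R,4R)-2-(7-hydroxy-2,2-dimethyl-2H-chromen-6-yl)-5,7-dimethoxy-8-prenylchroman-4-ol | COc1cc(OC)c2c(c1CC=C(C)C)O[C@@H](c1cc3c(cc1O)OC(C)(C)C=C3)C[C@H]2O
F3 | step 4 | (2S)-2-[7-(tert-butyldimethylsilyloxy)-2,2-dimethyl-2H-chromen-6-yl]-5,7-dimethoxy-8-prenylchroman-4-one | COc1cc(OC)c2c(c1CC=C(C)C)O[C@H](c1cc3c(cc1O[Si](C)(C)C(C)(C)C)OC(C)(C)C=C3)CC2=O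
F4 | step 4 | (2S)-2-[7-(tert-butyldimethylsilyloxy)-2,2-dimethyl-2H-chromen-6-yl]-5-hydroxy-7-methoxy-8-prenylchroman-4-one | COc1cc(O)c2c(c1CC=C(C)C)O[C@H](c1cc3c(cc1O[Si](C)(C)C(C)(C)C)OC(C)(C)C=C3)CC2=O
F5 | step 2 | 1,3-dimethoxy-5-(2-methylbut-3-yn-2-yloxy)benzene | C#CC(C)(C)Oc1cc(OC)cc(OC)c1
F6 | step 2 | 1,3-dimethoxy-5-(2-methylbut-3-en-2-yloxy)benzene | C=CC(C)(C)Oc1cc(OC)cc(OC)c1
F7 | step 2 | 3,5-dimethoxy-2-(3-methylbut-2-en-1-yl)phenol | COc1cc(O)c(CC=C(C)C)c(OC)c1
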